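**Retrosynthetic overview**

1. Germacrane numbering: carbocycle C1H2–C2H=C3–C4(Me)(OH)–C5H2–C6H(OAc)–C7–C8=C9H–C10(Me), ether O bridging C3 and C10 (2,3-dihydrofuran), butenolide C7=C11(C13H2OAc)–C12(=O)–O–C8. The strategy rests on C6 (an aldehyde-derived carbinol carbon) and C7 (the β-carbon of the butenolide ring) both being electrophiles: their reductive union closes the ten-membered carbocycle C1–C10 last and creates C6.
2. After ring closure only desilylation and acetylation of O6 and O13 remain. C13 travels as a TBS ether, because an acetate there would be expelled from the furanolate that builds C8–C9.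
3. C8=C9 (E): vinylogous aldol addition of a 4-iodo-2-silyloxyfuran to the C9 aldehyde, then anti-dehydration. The iodobutenolide ring comes from iodolactonisation of an allenoic acid made from but-2-yne-1,4-diol.
4. Dihydrofuran ring: 5-endo-dig cycloisomerisation after C1–C2 union of a citramalate-derived alkyne (C2–C6, C15, C4 from the chiral pool) with an epoxide from asymmetric epoxidation of 2-methylprop-2-en-1-ol (C1, C9, C10, C14).
5. Order of ring formation: butenolide (in its fragment), dihydrofuran, ten-membered carbocycle.

Key step: step 21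

Remark: atom labels follow the germacrane numbering above; 23 is drawn as one of the two C8/C9-anti diastereomers, because both should lose water to the same alkene 24.

**Route**

Step 1
Reactants: 1 (S)-citramalic acid
Product: 2 2-[(4S)-2,2,4-trimethyl-5-oxo-1,3-dioxolan-4-yl]acetic acid
Conditions: 2,2-dimethoxypropane, PTSA (cat.), CH2Cl2, rt
Reagents that add atoms: 2,2-dimethoxypropane, COC(C)(C)OC
Why: Acid-catalysed acetalisation of the α-hydroxy acid forms the five-membered 1,3-dioxolan-4-one, which ties up the future C3 carboxyl and the C4 hydroxyl, leaves the future C6 carboxyl free and does not touch the stereocentre.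

Step 2
Reactants: 2 2-[(4S)-2,2,4-trimethyl-5-oxo-1,3-dioxolan-4-yl]acetic acid
Product: 4 (3S)-3-hydroxy-3-methyloxolan-2-one, via hydroxy dioxolanone 3 (not isolated)
Conditions: BH3·SMe2, THF, 0 °C → rt; MeOH quench; then PTSA (cat.), CH2Cl2, rt
Reagents that add atoms: none
Why: Borane reduces the free carboxylic acid much faster than the dioxolanone ester, and under acid catalysis the new primary alcohol should translactonise onto the activated dioxolanone carbonyl with loss of acetone to give the γ-lactone (chemoselective borane reduction followed by lactonisation).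

Step 3
Reactants: 4 (3S)-3-hydroxy-3-methyloxolan-2-one
Product: 5 (3S)-3-methyloxolane-2,3-diol (lactol, both anomers)
Conditions: i-Bu2AlH (2.2 equiv), CH2Cl2, −78 °C; Rochelle salt work-up
Reagents that add atoms: none
Why: Reduction of a γ-lactone with i-Bu2AlH at −78 °C stops at the lactol because the aluminium hemiacetal is stable in the cold, the first equivalent being taken up by the tertiary hydroxyl.

Step 4
Reactants: 5 (3S)-3-methyloxolane-2,3-diol
Product: 6 (3S)-3-methylpent-4-yne-1,3-diol
Conditions: dimethyl (1-diazo-2-oxopropyl)phosphonate, K2CO3, MeOH, 0 °C → rt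
Reagents that add atoms: dimethyl (1-diazo-2-oxopropyl)phosphonate, COP(=O)(OC)C(=[N+]=[N-])C(C)=O
Why: The lactol is in equilibrium with its open hydroxy aldehyde, which the diazomethylphosphonate anion released from the reagent converts into the terminal alkyne (Ohira–Bestmann homologation), adding C2 under conditions that cannot affect the quaternary carbinol centre.

Step 5
Reactants: 6 (3S)-3-methylpent-4-yne-1,3-diol
Product: 7 (3S)-3-methyl-3,5-bis(triethylsilyloxy)pent-1-yne
Conditions: TESOTf (2.4 equiv), 2,6-lutidine, CH2Cl2, −78 → 0 °C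
Reagents that add atoms: triethylsilyl trifluoromethanesulfonate, CC[Si](CC)(CC)OS(=O)(=O)C(F)(F)F
Why: The silyl triflate with 2,6-lutidine silylates both the primary and the hindered tertiary propargylic hydroxyl (silyl ether formation), giving ethers that can later be told apart by their steric environment.

Step 6
Reactants: 8 2-methylprop-2-en-1-ol
Product: 9 (R)-(2-methyloxiran-2-yl)methanol
Conditions: Ti(OiPr)4 (5 mol %), D-(−)-diisopropyl tartrate (6 mol %), t-BuOOH, 4 Å MS, CH2Cl2, −20 °C
Reagents that add atoms: tert-butyl hydroperoxide, CC(C)(C)OO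
Why: Sharpless asymmetric epoxidation of the allylic alcohol with the D-(−)-tartrate ligand delivers oxygen to the face that gives the (R)-epoxy alcohol, which sets the future C10 stereocentre by reagent control.

Step 7
Reactants: 9 (R)-(2-methyloxiran-2-yl)methanol
Product: 10 (2S)-2-{[(4-methoxybenzyl)oxy]methyl}-2-methyloxirane
Conditions: NaH, 4-methoxybenzyl chloride, Bu4NI (cat.), THF/DMF, 0 °C → rt
Reagents that add atoms: 4-methoxybenzyl chloride, COc1ccc(CCl)cc1
Why: Williamson etherification of the primary alkoxide protects O9 without opening the epoxide, and the descriptor changes from R to S only because the ether outranks the ring carbon.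

Step 8
Reactants: 7 (3S)-3-methyl-3,5-bis(triethylsilyloxy)pent-1-yne; 10 (2S)-2-{[(4-methoxybenzyl)oxy]methyl}-2-methyloxirane
Product: 12 (2S,6S)-1-[(4-methoxybenzyl)oxy]-2,6-dimethyl-6,8-bis(triethylsilyloxy)oct-4-yn-2-ol, via lithium acetylide 11 (not isolated)
Conditions: 7, n-BuLi, THF, −78 °C; BF3·OEt2; then 10, −78 °C
Reagents that add atoms: none
Why: The lithium acetylide, activated by BF3·OEt2, opens the BF3-complexed 2,2-disubstituted epoxide at its unsubstituted carbon in an SN2 manner (BF3-mediated alkynylation of an epoxide), so the C1–C2 bond forms and the C10 stereocentre is carried over unchanged as the tertiary alcohol.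

Step 9
Reactants: 12 (2S,6S)-1-[(4-methoxybenzyl)oxy]-2,6-dimethyl-6,8-bis(triethylsilyloxy)oct-4-yn-2-ol
Product: 13 (2S)-5-[(2S)-2,4-bis(triethylsilyloxy)butan-2-yl]-2-{[(4-methoxybenzyl)oxy]methyl}-2-methyl-2,3-dihydrofuran
Conditions: AuCl(PPh3) (2 mol %), AgOTf (2 mol %), 4 Å MS, toluene, rt; Et3N quench
Reagents that add atoms: none
Why: The cationic monovalent gold catalyst activates the internal alkyne for anti attack of the tertiary C10 hydroxyl on C3 (5-endo-dig cycloisomerisation of a homopropargylic alcohol), the only ring size open to it, and protodeauration gives the 2,3-dihydrofuran without touching either stereocentre.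

Step 10
Reactants: 13 (2S)-5-[(2S)-2,4-bis(triethylsilyloxy)butan-2-yl]-2-{[(4-methoxybenzyl)oxy]methyl}-2-methyl-2,3-dihydrofuran
Product: 14 {(2S)-5-[(2S)-2,4-bis(triethylsilyloxy)butan-2-yl]-2-methyl-2,3-dihydrofuran-2-yl}methanol
Conditions: DDQ, CH2Cl2/pH 7 phosphate buffer (10:1), 0 °C
Reagents that add atoms: none
Why: DDQ oxidises the electron-rich 4-methoxybenzyl ether to an oxocarbenium ion that water cleaves (oxidative PMB removal), and the cold buffered medium is chosen so that the silyl ethers and the enol ether, whose quaternary C10 blocks dehydrogenation to a furan, should survive.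

Step 11
Reactants: 14 {(2S)-5-[(2S)-2,4-bis(triethylsilyloxy)butan-2-yl]-2-methyl-2,3-dihydrofuran-2-yl}methanol
Product: 15 (2S)-5-[(2S)-2,4-bis(triethylsilyloxy)butan-2-yl]-2-methyl-2,3-dihydrofuran-2-carbaldehyde
Conditions: SO3·pyridine, DMSO, i-Pr2NEt, CH2Cl2, 0 °C
Reagents that add atoms: none
Why: Parikh–Doering oxidation converts the neopentyl primary alcohol into the C9 aldehyde under basic, non-aqueous conditions that spare the enol ether and the silyl ethers, and the α-quaternary aldehyde can neither epimerise nor enolise.

Step 12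
Reactants: 16 but-2-yne-1,4-diol
Product: 17 4-(tert-butyldimethylsilyloxy)but-2-yn-1-ol
Conditions: NaH (1 equiv), TBSCl (1 equiv), THF, 0 °C → rt, diol in excess
Reagents that add atoms: tert-butyldimethylsilyl chloride, CC(C)(C)[Si](C)(C)Cl
Why: Silylation of the symmetrical diol with one equivalent of base and silyl chloride in the presence of excess diol should give mainly the mono ether (statistical desymmetrisation by silyl ether formation), which becomes the protected O13.

Step 13
Reactants: 17 4-(tert-butyldimethylsilyloxy)but-2-yn-1-ol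
Product: 18 4-(tert-butyldimethylsilyloxy)but-2-yn-1-yl methyl carbonate
Conditions: ClCO2Me, pyridine, CH2Cl2, 0 °C
Reagents that add atoms: methyl chloroformate, COC(=O)Cl
Why: Acylation of the free propargylic alcohol with the chloroformate gives the carbonate (carbonate formation) that serves as leaving group and methoxide source in the next step.

Step 14
Reactants: 18 4-(tert-butyldimethylsilyloxy)but-2-yn-1-yl methyl carbonate
Product: 19 methyl 2-[(tert-butyldimethylsilyloxy)methyl]buta-2,3-dienoate
Conditions: Pd(OAc)2 (2 mol %), PPh3 (8 mol %), CO (10 atm), MeOH, 45 °C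
Reagents that add atoms: carbon monoxide, [C-]#[O+]
Why: Zerovalent palladium formed in the flask displaces the propargylic carbonate in an SN2′ sense to an allenylpalladium species whose CO insertion and methanolysis give the 2,3-dienoate with the ester (C12) on the carbon that bears the silyloxymethyl group (palladium-catalysed carbonylation of a propargylic carbonate).

Step 15
Reactants: 19 methyl 2-[(tert-butyldimethylsilyloxy)methyl]buta-2,3-dienoate
Product: 20 2-[(tert-butyldimethylsilyloxy)methyl]buta-2,3-dienoic acid
Conditions: LiOH, THF/H2O, 0 °C; then cold aq. HCl to pH 3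
Reagents that add atoms: lithium hydroxide, [Li+].[OH-]
Why: Saponification of the methyl ester at 0 °C with brief cold acidification gives the allenoic acid (ester hydrolysis), the 2-substituent excluding isomerisation to a conjugated 2-alkynoate.

Step 16
Reactants: 20 2-[(tert-butyldimethylsilyloxy)methyl]buta-2,3-dienoic acid
Product: 21 3-[(tert-butyldimethylsilyloxy)methyl]-4-iodofuran-2(5H)-one
Conditions: I2, NaHCO3, MeCN, 0 °C → rt, dark
Reagents that add atoms: iodine, II
Why: Iodine adds to the central allene carbon and the carboxylate closes on the terminal CH2 (iodolactonisation of a 2,3-allenoic acid), which forms the butenolide ring and places the iodide on C7 and the silyloxymethyl group on C11 in one operation.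

Step 17
Reactants: 15 (2S)-5-[(2S)-2,4-bis(triethylsilyloxy)butan-2-yl]-2-methyl-2,3-dihydrofuran-2-carbaldehyde; 21 3-[(tert-butyldimethylsilyloxy)methyl]-4-iodofuran-2(5H)-one
Product: 23 (5R)-3-[(tert-butyldimethylsilyloxy)methyl]-5-[(S)-hydroxy{(2S)-5-[(2S)-2,4-bis(triethylsilyloxy)butan-2-yl]-2-methyl-2,3-dihydrofuran-2-yl}methyl]-4-iodofuran-2(5H)-one (C8/C9 anti), via silyloxyfuran 22 (not isolated)
Conditions: 21, TMSOTf, Et3N, Et2O, 0 °C, filter and concentrate; then 15, TBAF (1.0 equiv, dried), THF, −78 °C; AcOH, −78 °C
Reagents that add atoms: none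
Why: Fluoride releases the furanolate from the 2-silyloxyfuran and this adds through its γ-carbon C8 to the non-enolisable aldehyde (fluoride-promoted vinylogous Mukaiyama aldol addition), a mode known to favour the anti (erythro) C8/C9 adduct through an open transition state, while either facial course with respect to C10 gives an anti adduct that leads to the same alkene.

Step 18
Reactants: 23 anti aldol adduct
Product: 24 (5E)-3-[(tert-butyldimethylsilyloxy)methyl]-5-({(2S)-5-[(2S)-2,4-bis(triethylsilyloxy)butan-2-yl]-2-methyl-2,3-dihydrofuran-2-yl}methylidene)-4-iodofuran-2(5H)-one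
Conditions: PPh3/DIAD (betaine pre-formed), THF, 0 °C → rt
Reagents that add atoms: none
Why: Under Mitsunobu conditions the C9 hydroxyl becomes an oxyphosphonium leaving group and the acidic C8–H is removed antiperiplanar to it in a concerted E2 process (anti-selective Mitsunobu dehydration of a γ-(α-hydroxyalkyl)butenolide), so the anti adduct should give the E-alkene with C10 on the C7 side, substitution being shut off at the neopentyl C9 and the early transition state of the very good leaving group keeping the strain between iodine and C10 low.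

Step 19
Reactants: 24 E-alkylidene iodobutenolide bis(triethylsilyl) ether
Product: 25 (5E)-3-[(tert-butyldimethylsilyloxy)methyl]-5-({(2S)-5-[(2S)-4-hydroxy-2-(triethylsilyloxy)butan-2-yl]-2-methyl-2,3-dihydrofuran-2-yl}methylidene)-4-iodofuran-2(5H)-one
Conditions: HF·pyridine, pyridine, THF, 0 °C
Reagents that add atoms: none
Why: Buffered HF·pyridine cleaves the unhindered primary triethylsilyl ether far faster than the primary TBS ether or the tertiary triethylsilyl ether (selective desilylation), and the excess pyridine keeps the medium mild enough for the enol ether.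

Step 20
Reactants: 25 primary C6 alcohol
Product: 26 (3S)-3-{(5S)-5-[(E)-{4-[(tert-butyldimethylsilyloxy)methyl]-3-iodo-5-oxofuran-2(5H)-ylidene}methyl]-5-methyl-4,5-dihydrofuran-2-yl}-3-(triethylsilyloxy)butanal (seco iodo aldehyde)
Conditions: Dess–Martin periodinane, NaHCO3, CH2Cl2, 0 °C → rt
Reagents that add atoms: none
Why: Dess–Martin oxidation buffered with NaHCO3 gives the β-silyloxy aldehyde at neutral pH, without β-elimination and without touching the vinyl iodide, the enol lactone or the enol ether.

Step 21
Reactants: 26 seco iodo aldehyde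
Product: 27 (4S,6S,10S,8E)-13-(tert-butyldimethylsilyloxy)-6-hydroxy-4-(triethylsilyloxy)-3,10-epoxygermacra-2,7(11),8-trien-12,8-olide (macrocyclic C6 carbinol)
Conditions: CrCl2 (20 mol %), NiCl2·glyme (2 mol %), Cp2ZrCl2 (1.5 equiv), Bu4NPF6 (0.1 M), DMF, undivided cell, Al anode, Ni-foam cathode, constant current (about 2.5 F/mol), 26 added by syringe pump to 2 mM, rt
Reagents that add atoms: none
Why: The cathode keeps chromium in its divalent state, which reduces the NiCl2 co-catalyst to zerovalent nickel; this inserts into the C7–I bond of the electron-poor iodobutenolide, the alkenyl group passes to trivalent chromium, the alkenylchromium species adds to the C6 aldehyde, and Cp2ZrCl2 takes over the alkoxide so that chromium returns to the cycle. The closest known reaction type is the chromium-catalysed electrochemical Nozaki–Hiyama–Kishi coupling of alkenyl halides with aldehydes, together with the stoichiometric CrCl2/NiCl2 macrocyclisation of iodoalkenes onto aldehydes. The ten-membered carbocycle C1–C10 closes in a 10-exo-trig mode by attack of C7 on the carbonyl carbon C6, and the dihydrofuran ring, the E-configured C8=C9 bond that holds C10 on the C7 side and the planar butenolide leave only the C3–C4, C4–C5 and C5–C6 bonds free to rotate, so the two ends already lie near one another. The new C6 stereocentre should form with the 4,6-anti relationship (6S), because the β-silyloxy aldehyde is attacked in the dipole-minimised conformation in which the C4–O bond points away from the carbonyl group and the C4 methyl group turns outward from the forming ring. The step needs ring closure to win over intermolecular coupling and one face of the aldehyde to be attacked: the first is secured by the three rigid elements of the substrate together with slow addition at high dilution, the second by the silyloxy-bearing quaternary C4 next to the carbonyl chain, while zerovalent nickel selects the C7–I bond and leaves the lactone, the silyl ethers and the enol ether alone.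

Step 22
Reactants: 27 macrocyclic C6 carbinol
Product: 28 (4S,6S,10S,8E)-4,6,13-trihydroxy-3,10-epoxygermacra-2,7(11),8-trien-12,8-olide
Conditions: TBAF, AcOH (1:1), THF, 0 °C → rt
Reagents that add atoms: none
Why: Acetic-acid-buffered fluoride removes the primary allylic TBS ether and the tertiary triethylsilyl ether at near-neutral pH (fluoride desilylation), which protects both the base-sensitive enol lactone and the acid-sensitive enol ether.

Step 23
Reactants: 28 triol
Product: 29 (4S,6S,10S,8E)-6,13-diacetoxy-4-hydroxy-3,10-epoxygermacra-2,7(11),8-trien-12,8-olide (CNP0144020.1)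
Conditions: Ac2O (2.5 equiv), pyridine, DMAP (cat.), CH2Cl2, 0 °C
Reagents that add atoms: acetic anhydride, CC(=O)OC(C)=O
Why: Acetic anhydride with pyridine and catalytic DMAP acylates the primary C13 and the secondary C6 hydroxyl (esterification), while the tertiary C4 hydroxyl is too hindered to react at 0 °C, which should give the target with all three stereocentres (4S, 6S, 10S) unchanged.

**Compound list**

1 | (S)-citramalic acid, (2S)-2-hydroxy-2-methylbutanedioic acid | OC(=O)[C@@](C)(O)CC(=O)O | starting material
2 | 2-[(4S)-2,2,4-trimethyl-5-oxo-1,3-dioxolan-4-yl]acetic acid | CC1(C)OC(=O)[C@](C)(CC(=O)O)O1 | intermediate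
3 | (5S)-5-(2-hydroxyethyl)-2,2,5-trimethyl-1,3-dioxolan-4-one | CC1(C)OC(=O)[C@](C)(CCO)O1 | intermediate (not isolated)
4 | (3S)-3-hydroxy-3-methyloxolan-2-one | O=C1OCC[C@]1(C)O | intermediate
5 | (3S)-3-methyloxolane-2,3-diol (lactol, both anomers) | OC1OCC[C@]1(C)O | intermediate
6 | (3S)-3-methylpent-4-yne-1,3-diol | C#C[C@@](C)(O)CCO | intermediate
7 | (3S)-3-methyl-3,5-bis(triethylsilyloxy)pent-1-yne | C#C[C@@](C)(O[Si](CC)(CC)CC)CCO[Si](CC)(CC)CC | intermediate
8 | 2-methylprop-2-en-1-ol | CC(=C)CO | starting material
9 | (R)-(2-methyloxiran-2-yl)methanol | OC[C@]1(C)CO1 | intermediate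
10 | (2S)-2-{[(4-methoxybenzyl)oxy]methyl}-2-methyloxirane | COc1ccc(COC[C@]2(C)CO2)cc1 | intermediate
11 | lithium acetylide of 7 | [Li]C#C[C@@](C)(O[Si](CC)(CC)CC)CCO[Si](CC)(CC)CC | intermediate (not isolated)
12 | (2S,6S)-1-[(4-methoxybenzyl)oxy]-2,6-dimethyl-6,8-bis(triethylsilyloxy)oct-4-yn-2-ol | COc1ccc(COC[C@@](C)(O)CC#C[C@@](C)(O[Si](CC)(CC)CC)CCO[Si](CC)(CC)CC)cc1 | intermediate
13 | (2S)-5-[(2S)-2,4-bis(triethylsilyloxy)butan-2-yl]-2-{[(4-methoxybenzyl)oxy]methyl}-2-methyl-2,3-dihydrofuran | COc1ccc(COC[C@]2(C)CC=C(O2)[C@@](C)(O[Si](CC)(CC)CC)CCO[Si](CC)(CC)CC)cc1 | intermediate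
14 | {(2S)-5-[(2S)-2,4-bis(triethylsilyloxy)butan-2-yl]-2-methyl-2,3-dihydrofuran-2-yl}methanol | OC[C@]1(C)CC=C(O1)[C@@](C)(O[Si](CC)(CC)CC)CCO[Si](CC)(CC)CC | intermediate
15 | (2S)-5-[(2S)-2,4-bis(triethylsilyloxy)butan-2-yl]-2-methyl-2,3-dihydrofuran-2-carbaldehyde | O=C[C@]1(C)CC=C(O1)[C@@](C)(O[Si](CC)(CC)CC)CCO[Si](CC)(CC)CC | intermediate
16 | but-2-yne-1,4-diol | OCC#CCO | starting material
17 | 4-(tert-butyldimethylsilyloxy)but-2-yn-1-ol | CC(C)(C)[Si](C)(C)OCC#CCO | intermediate
18 | 4-(tert-butyldimethylsilyloxy)but-2-yn-1-yl methyl carbonate | COC(=O)OCC#CCO[Si](C)(C)C(C)(C)C | intermediate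
19 | methyl 2-[(tert-butyldimethylsilyloxy)methyl]buta-2,3-dienoate | COC(=O)C(CO[Si](C)(C)C(C)(C)C)=C=C | intermediate
20 | 2-[(tert-butyldimethylsilyloxy)methyl]buta-2,3-dienoic acid | OC(=O)C(CO[Si](C)(C)C(C)(C)C)=C=C | intermediate
21 | 3-[(tert-butyldimethylsilyloxy)methyl]-4-iodofuran-2(5H)-one | CC(C)(C)[Si](C)(C)OCC1=C(I)COC1=O | intermediate
22 | 3-[(tert-butyldimethylsilyloxy)methyl]-4-iodo-2-(trimethylsilyloxy)furan | C[Si](C)(C)Oc1occ(I)c1CO[Si](C)(C)C(C)(C)C | intermediate (not isolated)
23 | (5R)-3-[(tert-butyldimethylsilyloxy)methyl]-5-[(S)-hydroxy{(2S)-5-[(2S)-2,4-bis(triethylsilyloxy)butan-2-yl]-2-methyl-2,3-dihydrofuran-2-yl}methyl]-4-iodofuran-2(5H)-one (C8/C9 anti) | CC(C)(C)[Si](C)(C)OCC1=C(I)[C@H](OC1=O)[C@H](O)[C@]2(C)CC=C(O2)[C@@](C)(O[Si](CC)(CC)CC)CCO[Si](CC)(CC)CC | intermediate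
24 | (5E)-3-[(tert-butyldimethylsilyloxy)methyl]-5-({(2S)-5-[(2S)-2,4-bis(triethylsilyloxy)butan-2-yl]-2-methyl-2,3-dihydrofuran-2-yl}methylidene)-4-iodofuran-2(5H)-one | CC(C)(C)[Si](C)(C)OCC1=C(I)/C(=C\[C@]2(C)CC=C(O2)[C@@](C)(O[Si](CC)(CC)CC)CCO[Si](CC)(CC)CC)OC1=O | intermediate
25 | (5E)-3-[(tert-butyldimethylsilyloxy)methyl]-5-({(2S)-5-[(2S)-4-hydroxy-2-(triethylsilyloxy)butan-2-yl]-2-methyl-2,3-dihydrofuran-2-yl}methylidene)-4-iodofuran-2(5H)-one | CC(C)(C)[Si](C)(C)OCC1=C(I)/C(=C\[C@]2(C)CC=C(O2)[C@@](C)(O[Si](CC)(CC)CC)CCO)OC1=O | intermediate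
26 | (3S)-3-{(5S)-5-[(E)-{4-[(tert-butyldimethylsilyloxy)methyl]-3-iodo-5-oxofuran-2(5H)-ylidene}methyl]-5-methyl-4,5-dihydrofuran-2-yl}-3-(triethylsilyloxy)butanal (seco iodo aldehyde) | CC(C)(C)[Si](C)(C)OCC1=C(I)/C(=C\[C@]2(C)CC=C(O2)[C@@](C)(O[Si](CC)(CC)CC)CC=O)OC1=O | intermediate
27 | (4S,6S,10S,8E)-13-(tert-butyldimethylsilyloxy)-6-hydroxy-4-(triethylsilyloxy)-3,10-epoxygermacra-2,7(11),8-trien-12,8-olide (macrocyclic C6 carbinol) | CC(C)(C)[Si](C)(C)OCC1=C2/C(=C\[C@]3(C)CC=C(O3)[C@@](C)(O[Si](CC)(CC)CC)C[C@@H]2O)OC1=O | intermediate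
28 | (4S,6S,10S,8E)-4,6,13-trihydroxy-3,10-epoxygermacra-2,7(11),8-trien-12,8-olide | OCC1=C2/C(=C\[C@]3(C)CC=C(O3)[C@@](C)(O)C[C@@H]2O)OC1=O | intermediate
29 | (4S,6S,10S,8E)-6,13-diacetoxy-4-hydroxy-3,10-epoxygermacra-2,7(11),8-trien-12,8-olide (CNP0144020.1) | CC(=O)OCC1=C2/C(=C\[C@]3(C)CC=C(O3)[C@@](C)(O)C[C@@H]2OC(C)=O)OC1=O | target

**Step count and risks**

Total: 23 steps. Longest linear sequence: 16 steps from (S)-citramalic acid (steps 1–5, 8–11, 17–23).

Steps most likely to fail:

1. Step 21 (ring closure). The alkenylchromium species may add to the aldehyde with poor facial selectivity, so that the C6 epimer forms beside or instead of 27; reductive loss of iodine and intermolecular coupling are the other drains. Fallback: the stereocentre is then set by reagent control after the ring is closed. The crude carbinol (27 and its C6 epimer) is oxidised with Dess–Martin periodinane and NaHCO3 to the macrocyclic C6 ketone F1. This enone is reduced at −78 °C with the (R)-configured Corey–Bakshi–Shibata oxazaborolidine and catecholborane, which treats the alkenyl C7 side as the large group and should deliver hydride to the face that gives the (6S)-carbinol. The fallback sets out from 27 (as the epimer mixture) and comes back at 27.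

2. Step 18 (dehydration). The oxyphosphonium intermediate may lose the C8 proton first and ionise stepwise through the furanolate instead of by concerted anti-elimination; C10 can then turn away from the iodine and the Z-alkene results. Fallback: the alkene is formed only after ring closure, where the ten-membered ring should allow only the geometry with C7 and C10 on the same side. Compound 23 is acetylated at O9 (Ac2O, pyridine, 0 °C) to the C9 acetate F2. The primary triethylsilyl ether is removed (HF·pyridine, pyridine, THF, 0 °C) to give the primary alcohol F3, which is oxidised (Dess–Martin periodinane, NaHCO3) to the aldehyde F4. F4 is cyclised under the conditions of step 21 to the macrocyclic acetoxy carbinol F5. DBU in CH2Cl2 at 0 °C then removes the acidic C8–H and expels the C9 acetate, which leaves far more readily than the C13 silyloxide, to give 27. The fallback sets out from 23 and comes back at 27.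

3. Step 17 (vinylogous aldol addition). Simple diastereoselectivity may be poor, so that the syn (threo) C8/C9 adduct forms in a large share; under anti-elimination this isomer would give the Z-alkene.

**Further compounds**

F1 | step 21 | (4S,10S,8E)-13-(tert-butyldimethylsilyloxy)-6-oxo-4-(triethylsilyloxy)-3,10-epoxygermacra-2,7(11),8-trien-12,8-olide (macrocyclic C6 ketone) | CC(C)(C)[Si](C)(C)OCC1=C2/C(=C\[C@]3(C)CC=C(O3)[C@@](C)(O[Si](CC)(CC)CC)CC2=O)OC1=O
F2 | step 18 | C9 acetate of 23 | CC(C)(C)[Si](C)(C)OCC1=C(I)[C@H](OC1=O)[C@H](OC(C)=O)[C@]2(C)CC=C(O2)[C@@](C)(O[Si](CC)(CC)CC)CCO[Si](CC)(CC)CC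
F3 | step 18 | C9 acetate with free primary C6 hydroxyl | CC(C)(C)[Si](C)(C)OCC1=C(I)[C@H](OC1=O)[C@H](OC(C)=O)[C@]2(C)CC=C(O2)[C@@](C)(O[Si](CC)(CC)CC)CCO
F4 | step 18 | C9 acetate C6 aldehyde (seco iodo aldehyde with saturated C8–C9) | CC(C)(C)[Si](C)(C)OCC1=C(I)[C@H](OC1=O)[C@H](OC(C)=O)[C@]2(C)CC=C(O2)[C@@](C)(O[Si](CC)(CC)CC)CC=O
F5 | step 18 | macrocyclic C6 carbinol with C8–H and C9 acetate | CC(C)(C)[Si](C)(C)OCC1=C2[C@H](OC1=O)[C@H](OC(C)=O)[C@]3(C)CC=C(O3)[C@@](C)(O[Si](CC)(CC)CC)C[C@@H]2O
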